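## Retrosynthetic overview

1. The target is (2R,3R), 2,3-cis. The end game is hydrogenolysis of five benzyl ethers, preceded by ionic removal of a temporary oxygen at C-4 (leucoanthocyanidin oxidation level).
2. Rings A, B and the syringoyl ring are bought, and ring C is the only ring made. It is closed in one catalytic asymmetric formal [4+2] (oxa-Povarov) event that forms C2–C3 and C4–C4a. The four-atom unit is C4a=C8a–O1=C2(+), an O-aryl oxocarbenium ion. The two-atom unit C3=C4 is the (Z)-silyl enol ether of 2-oxoethyl syringate, so the ester arrives with the dienophile.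
3. Enabling feature: ring A is a symmetric phloroglucinol in which C-4a lies ortho to O-1 and O-5 and para to O-7, giving two equivalent, very nucleophilic ortho sites. The 4'-oxygen of ring B stabilises positive charge at C-2. C-3/C-4 is an oxygen-bearing carbon next to a benzylic carbon, so an enediol-type two-carbon unit fits with its stronger donor at C-4.
4. The cation precursor is a racemic α-acetoxy ether, made by reductive acetylation of the aryl ester of 3,5-bis(benzyloxy)phenol and 3,4-bis(benzyloxy)benzoic acid. The dienophile takes four steps from syringic acid.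

Key step: step 7

Flavan numbering is used throughout (O-1, C-2, C-3, C-4, C-4a, C-5 to C-8, C-8a; ring B primed).

Assumption: the sense of induction of the chiral acid in step 7 cannot be derived with certainty. The route is written for the enantiomer of the acid that leads to the (2R,3R) target.

## Route

Step 1
Reactants: 1 syringic acid (4-hydroxy-3,5-dimethoxybenzoic acid)
Product: 3 4-(benzyloxy)-3,5-dimethoxybenzoic acid, via benzyl ester 2 (not isolated)
Conditions: BnBr, K2CO3, DMF, 60 °C; then aq NaOH, MeOH, 60 °C; then aq HCl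
Reagents that add atoms: benzyl bromide BrCc1ccccc1; sodium hydroxide [Na+].[OH-]
Why: Williamson O-benzylation of phenol and carboxylate followed by saponification of the benzyl ester in the same flask should leave only the base-stable aryl benzyl ether.

Step 2
Reactants: 3 4-(benzyloxy)-3,5-dimethoxybenzoic acid
Product: 4 allyl 4-(benzyloxy)-3,5-dimethoxybenzoate
Conditions: allyl bromide, K2CO3, DMF, rt
Reagents that add atoms: allyl bromide C=CCBr
Why: SN2 O-alkylation of the carboxylate with an allylic halide is a standard ester synthesis and touches no other group.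

Step 3
Reactants: 4 allyl 4-(benzyloxy)-3,5-dimethoxybenzoate
Product: 6 2-oxoethyl 4-(benzyloxy)-3,5-dimethoxybenzoate, via ozonide 5 (not isolated)
Conditions: O3, CH2Cl2, −78 °C; then Me2S, −78 °C to rt
Reagents that add atoms: ozone [O-][O+]=O
Why: Ozonolysis (Criegee mechanism) with reductive work-up should cleave the terminal alkene, which reacts with ozone far faster than the ester-deactivated arene, to the known type of acyloxyacetaldehyde.

Step 4
Reactants: 6 2-oxoethyl 4-(benzyloxy)-3,5-dimethoxybenzoate
Product: 7 (Z)-2-[(tert-butyldimethylsilyl)oxy]ethenyl 4-(benzyloxy)-3,5-dimethoxybenzoate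
Conditions: tBuMe2SiOTf, Et3N, CH2Cl2, 0 °C to rt
Reagents that add atoms: tert-butyldimethylsilyl trifluoromethanesulfonate CC(C)(C)[Si](C)(C)OS(=O)(=O)C(F)(F)F
Why: Soft enolisation and O-silylation of the aldehyde (silyl enol ether formation) should favour the (Z)-isomer because 1,2-dioxygenated alkenes prefer the cis arrangement, and a minor (E)-isomer is removed on Et3N-deactivated silica.

Step 5
Reactants: 8 3,5-bis(benzyloxy)phenol; 9 3,4-bis(benzyloxy)benzoic acid
Product: 10 3,5-bis(benzyloxy)phenyl 3,4-bis(benzyloxy)benzoate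
Conditions: DCC, DMAP (cat.), CH2Cl2, rt
Reagents that add atoms: none
Why: Steglich esterification acylates the phenol oxygen under neutral conditions that leave the benzyl ethers alone.

Step 6
Reactants: 10 3,5-bis(benzyloxy)phenyl 3,4-bis(benzyloxy)benzoate
Product: 12 [3,4-bis(benzyloxy)phenyl][3,5-bis(benzyloxy)phenoxy]methyl acetate (racemic), via aluminium hemiacetal 11 (not isolated)
Conditions: iBu2AlH, CH2Cl2, −78 °C; then pyridine, DMAP, Ac2O, −78 to −20 °C; aq potassium sodium tartrate
Reagents that add atoms: acetic anhydride CC(=O)OC(C)=O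
Why: In this reductive acetylation of an ester, iBu2AlH adds once at −78 °C to give aluminium hemiacetal 11, which should be O-acetylated in situ faster than it collapses, and the new stereocentre is of no consequence because step 7 ionises it.

Step 7
Reactants: 12 [3,4-bis(benzyloxy)phenyl][3,5-bis(benzyloxy)phenoxy]methyl acetate (racemic); 7 (Z)-2-[(tert-butyldimethylsilyl)oxy]ethenyl 4-(benzyloxy)-3,5-dimethoxybenzoate
Product: 15 (2R,3S,4R)-5,7-bis(benzyloxy)-2-[3,4-bis(benzyloxy)phenyl]-4-[(tert-butyldimethylsilyl)oxy]-3,4-dihydro-2H-chromen-3-yl 4-(benzyloxy)-3,5-dimethoxybenzoate (2,3-cis-3,4-cis), via oxocarbenium ion 13 (not isolated), via silyloxocarbenium ion 14 (not isolated)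
Conditions: 7 (2 equiv), chiral imidodiphosphorimidate acid HN[P(=NSO2CF3)(3,3'-Ar2-1,1'-binaphthalene-2,2'-diolate)]2 with Ar = 3,5-(CF3)2C6H3 (5 mol %; the enantiomer that gives 2R,3S), 4 Å MS, toluene/CH2Cl2, −78 °C; Et3N quench
Reagents that add atoms: none
Why: Proposed new method: the chiral acid HX* protonates the acetate of racemic 12, which leaves in preference to the aryloxide because it is the better nucleofuge and the remaining cation keeps both the O-1 lone pair and the para 4'-benzyloxy group of ring B as donors, so both enantiomers of 12 converge on the planar (E)-O-aryl oxocarbenium ion 13 held as a contact ion pair with X*−; the acyloxy-bearing carbon of 7 then adds to C-2 (C2–C3 bond) to give silyloxocarbenium ion 14, whose C-4 is attacked at once by the ortho carbon C-4a of ring A (C4–C4a bond), and loss of the arenium proton returns HX* and releases acetic acid. The closest known reaction types are the oxa-Povarov reaction (SnCl4-promoted formal inverse-electron-demand [4+2] cycloaddition of cationic aryl 2-oxadienes with alkenes to chromans), the imidodiphosphorimidate-catalysed enantioselective addition of enolsilanes to oxocarbenium ions released from α-acetoxy ethers, and the Mukaiyama aldol addition of (Z)-2-acyloxy enolsilanes through their oxygenated carbon; new are the 1,2-dioxygenated dienophile in this cycloaddition and its control by a chiral anion. Ring C, the only ring closed, forms by a 6-(enolendo)-exo-trig Friedel–Crafts closure of C-4a onto the C4=O(+) unit or, if the two bonds form in concert, in the endo [4+2] mode. C-2 and C-3 are set together in the first bond formation: in (E)-13 ring B points outward, the (Z)-alkene holds both oxygen substituents endo below the cationic O1–C8a edge (the electrostatic preference behind 2,4-cis-selective Povarov reactions), outward plus endo means 2,3-cis, and the confined anion covers one face of C-2 and so fixes the absolute configuration 2R,3S (the same arrangement as 2R,3R once O-4 is gone). C-4 is set by suprafacial closure on the (Z)-alkene (expected 3,4-cis, 4R), and since step 8 erases it an epimer at C-4 is equally useful. The step needs regioselectivity, secured by the stronger donor OSi on the carbon that becomes C-4, site selectivity in ring A, which is no issue because its two ortho carbons are equivalent by symmetry and each lies ortho, ortho and para to three oxygens, and chemoselectivity against intermolecular Friedel–Crafts attack, secured by excess 7, dilution, low temperature and the fast intramolecular six-membered closure.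

Step 8
Reactants: 15 the all-cis 4-silyloxyflavan-3-yl ester from step 7
Product: 17 (2R,3R)-5,7-bis(benzyloxy)-2-[3,4-bis(benzyloxy)phenyl]-3,4-dihydro-2H-chromen-3-yl 4-(benzyloxy)-3,5-dimethoxybenzoate, via C-4 carbenium ion 16 (not isolated)
Conditions: Et3SiH, CF3CO2H, CH2Cl2, −40 to 0 °C; aq NaHCO3
Reagents that add atoms: none
Why: In this ionic hydrogenation (SN1), protonation expels the silanol because cation 16 is stabilised by O-5, O-7 and O-1 of ring A, and Et3SiH delivers hydride to C-4, which ceases to be a stereocentre, while C-2, C-3, the ester and the benzyl ethers should stay untouched at low temperature.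

Step 9
Reactants: 17 the penta-O-benzyl ester from step 8
Product: 18 (2R,3R)-2-(3,4-dihydroxyphenyl)-5,7-dihydroxy-3,4-dihydro-2H-chromen-3-yl 4-hydroxy-3,5-dimethoxybenzoate (target)
Conditions: H2 (1 atm), Pd(OH)2/C, THF/MeOH, rt; filtration under argon
Reagents that add atoms: none
Why: Catalytic hydrogenolysis cleaves the five exocyclic O–CH2Ph bonds much faster than the endocyclic secondary C2–O1 bond, and it leaves the ester and both stereocentres unchanged.

## Compound list

1 | syringic acid | COc1cc(C(=O)O)cc(OC)c1O | starting material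
2 | benzyl 4-(benzyloxy)-3,5-dimethoxybenzoate (not isolated) | COc1cc(C(=O)OCc2ccccc2)cc(OC)c1OCc1ccccc1 | intermediate
3 | 4-(benzyloxy)-3,5-dimethoxybenzoic acid | COc1cc(C(=O)O)cc(OC)c1OCc1ccccc1 | intermediate
4 | allyl 4-(benzyloxy)-3,5-dimethoxybenzoate | COc1cc(C(=O)OCC=C)cc(OC)c1OCc1ccccc1 | intermediate
5 | (1,2,4-trioxolan-3-yl)methyl 4-(benzyloxy)-3,5-dimethoxybenzoate, secondary ozonide, racemic (not isolated) | COc1cc(C(=O)OCC2OCOO2)cc(OC)c1OCc1ccccc1 | intermediate
6 | 2-oxoethyl 4-(benzyloxy)-3,5-dimethoxybenzoate | COc1cc(C(=O)OCC=O)cc(OC)c1OCc1ccccc1 | intermediate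
7 | (Z)-2-[(tert-butyldimethylsilyl)oxy]ethenyl 4-(benzyloxy)-3,5-dimethoxybenzoate | COc1cc(C(=O)O/C=C\O[Si](C)(C)C(C)(C)C)cc(OC)c1OCc1ccccc1 | intermediate
8 | 3,5-bis(benzyloxy)phenol | Oc1cc(OCc2ccccc2)cc(OCc2ccccc2)c1 | starting material
9 | 3,4-bis(benzyloxy)benzoic acid | OC(=O)c1ccc(OCc2ccccc2)c(OCc2ccccc2)c1 | starting material
10 | 3,5-bis(benzyloxy)phenyl 3,4-bis(benzyloxy)benzoate | O=C(Oc1cc(OCc2ccccc2)cc(OCc2ccccc2)c1)c1ccc(OCc2ccccc2)c(OCc2ccccc2)c1 | intermediate
11 | diisobutylaluminium alkoxide of the aryl hemiacetal, racemic (not isolated) | CC(C)C[Al](CC(C)C)OC(Oc1cc(OCc2ccccc2)cc(OCc2ccccc2)c1)c1ccc(OCc2ccccc2)c(OCc2ccccc2)c1 | intermediate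
12 | [3,4-bis(benzyloxy)phenyl][3,5-bis(benzyloxy)phenoxy]methyl acetate, racemic | CC(=O)OC(Oc1cc(OCc2ccccc2)cc(OCc2ccccc2)c1)c1ccc(OCc2ccccc2)c(OCc2ccccc2)c1 | intermediate
13 | (E)-[3,4-bis(benzyloxy)benzylidene][3,5-bis(benzyloxy)phenyl]oxonium, ion pair with the chiral anion (not isolated) | O(Cc1ccccc1)c1cc(OCc2ccccc2)cc(/[O+]=C/c2ccc(OCc3ccccc3)c(OCc3ccccc3)c2)c1 | intermediate
14 | O-silylated 3-aryl-3-aryloxy-2-acyloxypropanal cation, C2–C3 bond formed, ring C still open (not isolated) | COc1cc(C(=O)O[C@H](C=[O+][Si](C)(C)C(C)(C)C)[C@H](Oc2cc(OCc3ccccc3)cc(OCc3ccccc3)c2)c2ccc(OCc3ccccc3)c(OCc3ccccc3)c2)cc(OC)c1OCc1ccccc1 | intermediate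
15 | (2R,3S,4R)-5,7-bis(benzyloxy)-2-[3,4-bis(benzyloxy)phenyl]-4-[(tert-butyldimethylsilyl)oxy]-3,4-dihydro-2H-chromen-3-yl 4-(benzyloxy)-3,5-dimethoxybenzoate, all-cis | COc1cc(C(=O)O[C@@H]2[C@H](O[Si](C)(C)C(C)(C)C)c3c(OCc4ccccc4)cc(OCc4ccccc4)cc3O[C@@H]2c2ccc(OCc3ccccc3)c(OCc3ccccc3)c2)cc(OC)c1OCc1ccccc1 | intermediate
16 | C-4 carbenium ion of the protected flavan-3-yl ester (not isolated) | COc1cc(C(=O)O[C@@H]2[CH+]c3c(OCc4ccccc4)cc(OCc4ccccc4)cc3O[C@@H]2c2ccc(OCc3ccccc3)c(OCc3ccccc3)c2)cc(OC)c1OCc1ccccc1 | intermediate
17 | (2R,3R)-5,7-bis(benzyloxy)-2-[3,4-bis(benzyloxy)phenyl]-3,4-dihydro-2H-chromen-3-yl 4-(benzyloxy)-3,5-dimethoxybenzoate | COc1cc(C(=O)O[C@@H]2Cc3c(OCc4ccccc4)cc(OCc4ccccc4)cc3O[C@@H]2c2ccc(OCc3ccccc3)c(OCc3ccccc3)c2)cc(OC)c1OCc1ccccc1 | intermediate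
18 | (2R,3R)-2-(3,4-dihydroxyphenyl)-5,7-dihydroxy-3,4-dihydro-2H-chromen-3-yl 4-hydroxy-3,5-dimethoxybenzoate | COc1cc(C(=O)O[C@@H]2Cc3c(O)cc(O)cc3O[C@@H]2c2ccc(O)c(O)c2)cc(OC)c1O | target

## Step count and risks

Total step count: 9.
Longest linear sequence: 7 steps (1, 2, 3, 4, 7, 8, 9). Steps 5 and 6 form the second branch.

**Most likely to fail**

1. Step 7 (Proposed new method).
   - What may go wrong:
     - The anion may discriminate poorly between the faces of so large a cation.
     - Endo/exo (cis/trans) selectivity in the first bond formation may be weak.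
     - Ring A of a second molecule may attack the cation.
     - The acid may ionise the new C4–O bond and start oligomerisation.
   - Fallback (known chemistry, a chiral-pool relay in place of the cycloaddition): it sets out from acid 3 and comes back at 17. Commercial (−)-epicatechin is benzylated at its four phenols (BnBr, K2CO3, DMF, rt) to 5,7,3',4'-tetra-O-benzyl-(−)-epicatechin F1. F1 is then acylated at O-3 with 3 (DCC, DMAP, CH2Cl2, Steglich esterification) to give 17, after which only step 9 remains.

2. Step 6.
   - What may go wrong: the aluminium hemiacetal may collapse by loss of the aryloxide before it is acetylated, followed by over-reduction. The acetate may also hydrolyse during isolation.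
   - Fallback (approach from the ether oxidation level by oxidation instead of from the ester by reduction): it sets out from phenol 8 and comes back at 12. Phenol 8 is O-alkylated with commercial 3,4-bis(benzyloxy)benzyl chloride (K2CO3, DMF, rt) to 1,3-bis(benzyloxy)-5-{[3,4-bis(benzyloxy)phenyl]methoxy}benzene F2. DDQ with AcOH (4 Å MS, CH2Cl2, 0 °C) should then abstract hydride from the dialkoxybenzylic CH2, and acetic acid should capture the cation to give 12.

3. Step 8.
   - What may go wrong:
     - The C-4 cation may lose H-3 to give a flav-3-ene.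
     - It may be attacked by C-6 or C-8 of a second flavan.
     - The C2–O1 bond may open under acid, with epimerisation at C-2.
   - Fallback (capture of the cation by a much better nucleophile, then radical reduction instead of hydride transfer): it sets out from 15 and comes back at 17. Thiophenol with a catalytic amount of AcOH or pyridinium tosylate (CH2Cl2, 0 °C; thiolysis as known for 4-oxygenated flavans) should give the (2R,3S,4S)-4-(phenylsulfanyl)flavan-3-yl ester F3 by attack anti to the 3-acyloxy group. Bu3SnH and AIBN (toluene, 90 °C) should then cleave the benzylic C–S bond to give 17.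

## Further compounds

F1 | step 7 | 5,7,3',4'-tetra-O-benzyl-(−)-epicatechin | O[C@@H]1Cc2c(OCc3ccccc3)cc(OCc3ccccc3)cc2O[C@@H]1c1ccc(OCc2ccccc2)c(OCc2ccccc2)c1
F2 | step 6 | 1,3-bis(benzyloxy)-5-{[3,4-bis(benzyloxy)phenyl]methoxy}benzene | C(Oc1cc(OCc2ccccc2)cc(OCc2ccccc2)c1)c1ccc(OCc2ccccc2)c(OCc2ccccc2)c1
F3 | step 8 | (2R,3S,4S)-5,7-bis(benzyloxy)-2-[3,4-bis(benzyloxy)phenyl]-4-(phenylsulfanyl)-3,4-dihydro-2H-chromen-3-yl 4-(benzyloxy)-3,5-dimethoxybenzoate | COc1cc(C(=O)O[C@@H]2[C@@H](Sc3ccccc3)c3c(OCc4ccccc4)cc(OCc4ccccc4)cc3O[C@@H]2c2ccc(OCc3ccccc3)c(OCc3ccccc3)c2)cc(OC)c1OCc1ccccc1
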